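## Retrosynthetic overview

1. The acyl–allyl bond C4–C5 is made last, under visible light: target ⇐ allylic methyl carbonate 11 + isovaleryl radical from 4-methyl-2-oxopentanoic acid 12 (nickel/photoredox).
2. 11 ⇐ diol 10 ⇐ terminal allylic oxidation of the C20 furyl trienyl ester 8.
3. The C17 stereocenter comes from Mitsunobu inversion of the (1R)-alcohol 7. Alcohol 7 is formed (C16–C17 bond) by [2,3]-Wittig rearrangement with chirality transfer from the tertiary carbinol of natural (3S,6E)-nerolidol 1, etherified with 3-(bromomethyl)furan 2.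
4. Rings: the furan is the only ring; it is bought intact in 2 and no ring is formed.

Assumption: dextrorotatory (3S,6E)-nerolidol (natural isolate of high enantiomeric purity), 3-(bromomethyl)furan and 4-methyl-2-oxopentanoic acid are purchased.

## Route

Step 1
Reactants: 1 (3S,6E)-nerolidol; 2 3-(bromomethyl)furan
Product: 4 3-({[(3S,6E)-3,7,11-trimethyldodeca-1,6,10-trien-3-yl]oxy}methyl)furan, via potassium nerolidolate 3 (not isolated)
Conditions: KH, THF, 0 °C; then 2, Bu4NI (cat.), 0 °C to rt
Reagents that add atoms: none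
Why: Williamson ether synthesis of a tertiary potassium alkoxide with a reactive furylmethyl bromide; the C–O bond of the stereocenter is not touched, so 3S is kept.

Step 2
Reactants: 4 3-({[(3S,6E)-3,7,11-trimethyldodeca-1,6,10-trien-3-yl]oxy}methyl)furan
Product: 7 (1R,3E,7E)-1-(furan-3-yl)-4,8,12-trimethyltrideca-3,7,11-trien-1-ol, via lithiated ether 5 (not isolated), via lithium alkoxide 6 (not isolated)
Conditions: s-BuLi, THF, −78 to −40 °C; then H2O
Reagents that add atoms: none
Why: [2,3]-Wittig rearrangement in which the furylmethyl carbanion attacks the vinyl terminus suprafacially through a five-membered envelope, where the C3–O stereocenter of nerolidol fixes the face, the homoprenyl chain sits pseudo-equatorial (E alkene) and the furyl group exo, which sets 1R; the Z isomer (expected E:Z about 3:2, carrying 1S) is removed on AgNO3-impregnated silica gel, which also secures the enantiomeric purity of 7.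

Step 3
Reactants: 7 (1R,3E,7E)-1-(furan-3-yl)-4,8,12-trimethyltrideca-3,7,11-trien-1-ol
Product: 8 (1S,3E,7E)-1-(furan-3-yl)-4,8,12-trimethyltrideca-3,7,11-trien-1-yl 4-nitrobenzoate
Conditions: 4-nitrobenzoic acid, PPh3, DIAD, toluene, −20 °C to rt
Reagents that add atoms: 4-nitrobenzoic acid, O=C(O)c1ccc(cc1)[N+](=O)[O-]
Why: Mitsunobu reaction, in which SN2 displacement of the oxyphosphonium group by 4-nitrobenzoate inverts C1 from R to S, and the ester then shields the furyl carbinol during the oxidation.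

Step 4
Reactants: 8 (1S,3E,7E)-1-(furan-3-yl)-4,8,12-trimethyltrideca-3,7,11-trien-1-yl 4-nitrobenzoate
Product: 10 (1S,3E,7E,11E)-1-(furan-3-yl)-4,8,12-trimethyltrideca-3,7,11-triene-1,13-diol, via hydroxy nitrobenzoate 9 (not isolated)
Conditions: SeO2 (cat.), t-BuOOH, salicylic acid (cat.), CH2Cl2, 0 °C to rt; then K2CO3, MeOH, rt
Reagents that add atoms: selenium dioxide, O=[Se]=O (the oxygen it delivers is resupplied by tert-butyl hydroperoxide, CC(C)(C)OO)
Why: selenium dioxide allylic oxidation (ene reaction then [2,3]-shift) hydroxylates the E-methyl group of the least hindered, terminal trisubstituted alkene with E geometry, and K2CO3/MeOH transesterification then frees the secondary alcohol without breaking its C–O bond, so 1S is kept.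

Step 5
Reactants: 10 (1S,3E,7E,11E)-1-(furan-3-yl)-4,8,12-trimethyltrideca-3,7,11-triene-1,13-diol
Product: 11 (2E,6E,10E,13S)-13-(furan-3-yl)-13-hydroxy-2,6,10-trimethyltrideca-2,6,10-trien-1-yl methyl carbonate
Conditions: ClCO2Me (1.05 equiv), pyridine, CH2Cl2, −30 °C
Reagents that add atoms: methyl chloroformate, COC(=O)Cl
Why: chemoselective acylation, because the unhindered primary allylic hydroxyl reacts with the chloroformate far faster at −30 °C than the secondary furyl carbinol, which installs the leaving group for the last step.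

Step 6
Reactants: 11 (2E,6E,10E,13S)-13-(furan-3-yl)-13-hydroxy-2,6,10-trimethyltrideca-2,6,10-trien-1-yl methyl carbonate; 12 4-methyl-2-oxopentanoic acid (2 equiv)
Product: 13 (6E,10E,14E,17S)-17-(furan-3-yl)-17-hydroxy-2,6,10,14-tetramethylheptadeca-6,10,14-trien-4-one
Conditions: NiCl2(dme) (10 mol %), 4,4′-di-tert-butyl-2,2′-bipyridine (dtbbpy, 15 mol %), [Ir(dF(CF3)ppy)2(dtbbpy)]PF6 (2 mol %; dF(CF3)ppy = 2-(2,4-difluorophenyl)-5-(trifluoromethyl)pyridine), 2,6-lutidine (20 mol %), degassed DMF, blue LEDs (450 nm), 25 °C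
Reagents that add atoms: none
Why: Proposed new method: nickel/photoredox decarboxylative acyl–allyl coupling, in which the excited trivalent iridium complex oxidises the carboxylate of 12 to the isovaleryl radical (loss of CO2), zerovalent nickel ionises 11 to a syn π-allyl divalent nickel species whose departing methyl carbonate (CO2 + methoxide) is the only base needed to deprotonate further 12, radical capture gives an acyl(allyl) trivalent nickel that reductively eliminates at the unhindered CH2 terminus with retention of the E alkene, and divalent iridium returns monovalent nickel to zerovalent nickel; the acidic, base-free medium keeps the β,γ-unsaturated ketone out of conjugation and C17 is not involved; the closest known reaction types are the nickel/photoredox decarboxylative acyl–aryl coupling of α-keto acids and nickel- or palladium-catalysed allylic substitution of carbonates, and acyl-radical capture by a 2-methyl-substituted π-allyl nickel on a polyene has not been shown.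

## Compound list

1 | (3S,6E)-nerolidol, (3S,6E)-3,7,11-trimethyldodeca-1,6,10-trien-3-ol | C=C[C@@](C)(O)CC/C=C(\C)CCC=C(C)C | starting material
2 | 3-(bromomethyl)furan | BrCc1ccoc1 | starting material
3 | potassium (3S,6E)-3,7,11-trimethyldodeca-1,6,10-trien-3-olate | C=C[C@@](C)([O-])CC/C=C(\C)CCC=C(C)C.[K+] | intermediate
4 | 3-({[(3S,6E)-3,7,11-trimethyldodeca-1,6,10-trien-3-yl]oxy}methyl)furan | C=C[C@@](C)(OCc1ccoc1)CC/C=C(\C)CCC=C(C)C | intermediate
5 | lithiated ether, [furan-3-yl({[(3S,6E)-3,7,11-trimethyldodeca-1,6,10-trien-3-yl]oxy})methyl]lithium | C=C[C@@](C)(OC([Li])c1ccoc1)CC/C=C(\C)CCC=C(C)C | intermediate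
6 | lithium (1R,3E,7E)-1-(furan-3-yl)-4,8,12-trimethyltrideca-3,7,11-trien-1-olate | c1cocc1[C@H]([O-])C/C=C(\C)CC/C=C(\C)CCC=C(C)C.[Li+] | intermediate
7 | (1R,3E,7E)-1-(furan-3-yl)-4,8,12-trimethyltrideca-3,7,11-trien-1-ol | c1cocc1[C@H](O)C/C=C(\C)CC/C=C(\C)CCC=C(C)C | intermediate
8 | (1S,3E,7E)-1-(furan-3-yl)-4,8,12-trimethyltrideca-3,7,11-trien-1-yl 4-nitrobenzoate | c1cocc1[C@@H](OC(=O)c1ccc(cc1)[N+](=O)[O-])C/C=C(\C)CC/C=C(\C)CCC=C(C)C | intermediate
9 | (1S,3E,7E,11E)-1-(furan-3-yl)-13-hydroxy-4,8,12-trimethyltrideca-3,7,11-trien-1-yl 4-nitrobenzoate | c1cocc1[C@@H](OC(=O)c1ccc(cc1)[N+](=O)[O-])C/C=C(\C)CC/C=C(\C)CC/C=C(\C)CO | intermediate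
10 | (1S,3E,7E,11E)-1-(furan-3-yl)-4,8,12-trimethyltrideca-3,7,11-triene-1,13-diol | c1cocc1[C@@H](O)C/C=C(\C)CC/C=C(\C)CC/C=C(\C)CO | intermediate
11 | (2E,6E,10E,13S)-13-(furan-3-yl)-13-hydroxy-2,6,10-trimethyltrideca-2,6,10-trien-1-yl methyl carbonate | c1cocc1[C@@H](O)C/C=C(\C)CC/C=C(\C)CC/C=C(\C)COC(=O)OC | intermediate
12 | 4-methyl-2-oxopentanoic acid | CC(C)CC(=O)C(=O)O | starting material
13 | (6E,10E,14E,17S)-17-(furan-3-yl)-17-hydroxy-2,6,10,14-tetramethylheptadeca-6,10,14-trien-4-one | C/C(=C\CC/C(C)=C/C[C@H](O)c1ccoc1)CC/C=C(\C)CC(=O)CC(C)C | target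

## Step count and risks

Total steps: 6. Longest linear sequence: 6 (from 1).

The three steps most likely to fail:

**Step 2 ([2,3]-Wittig rearrangement).** The risks are competing lithiation at furan C2, an E:Z ratio near 3:2 that caps the yield of 7, and a demanding E/Z separation. The fallback changes how the furan is introduced; it sets out from 1 and comes back at 7, and it does not improve the E:Z ratio. Alcohol 1 is O-propargylated (KH, propargyl bromide, THF) to (3S,6E)-3,7,11-trimethyl-3-(prop-2-yn-1-yloxy)dodeca-1,6,10-triene F1. Treatment with n-BuLi (2.3 equiv, THF, −78 to −30 °C) gives the dilithiated propargyl ether F2, which rearranges by the same envelope model ([2,3]-Wittig of a propargyl ether, the best-behaved substrate class) to the dilithium alkoxide acetylide F3 and, on aqueous quench, to (3R,5E,9E)-6,10,14-trimethylpentadeca-5,9,13-trien-1-yn-3-ol F4. Heating F4 with 4-phenyloxazole (neat, 200 °C, sealed tube) builds the furan by Diels–Alder addition to the 7-oxa-2-azabicyclo[2.2.1]hepta-2,5-diene cycloadduct F5 and loss of benzonitrile, giving 7.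

**Step 4 (allylic oxidation).** The risks are attack of the oxidant on the furan and competing oxidation at the two internal alkenes. The fallback moves the oxidation ahead of the furan; it sets out from 1 and comes back at 9. Alcohol 1 is oxidised first (SeO2 cat., t-BuOOH, CH2Cl2) to (2E,6E,10S)-2,6,10-trimethyldodeca-2,6,11-triene-1,10-diol F6. TBSCl/imidazole silylates only the primary hydroxyl to give (3S,6E,10E)-12-{[tert-butyl(dimethyl)silyl]oxy}-3,7,11-trimethyldodeca-1,6,10-trien-3-ol F7. KH then 2 gives, through the potassium silyloxy alkoxide F8, the silyloxy furylmethyl ether F9. s-BuLi effects the same rearrangement through the lithiated silyloxy ether F10 and the lithium silyloxy alkoxide F11 to (1R,3E,7E,11E)-13-{[tert-butyl(dimethyl)silyl]oxy}-1-(furan-3-yl)-4,8,12-trimethyltrideca-3,7,11-trien-1-ol F12. Mitsunobu inversion as in step 3 gives the (1S) silyloxy 4-nitrobenzoate F13, and Bu4NF (buffered with AcOH, THF) removes the silyl group to give 9, which is methanolysed to 10 as in step 4.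

**Step 6 (proposed new coupling).** The risks are syn/anti isomerisation of the π-allyl nickel species (E/Z erosion), diene formation by β-hydride elimination, and inefficient radical capture. The fallback uses known polar chemistry; it sets out from 11 and comes back at 13. Carbonate 11 is alkylated with 3-methyl-1-nitrobutane (3 equiv) under Pd(PPh3)4 catalysis (zerovalent palladium, THF, rt; neutral Tsuji–Trost allylation, the liberated methoxide generating the nitronate). This gives (1S,3E,7E,11E)-1-(furan-3-yl)-4,8,12,16-tetramethyl-14-nitroheptadeca-3,7,11-trien-1-ol F14 as a mixture of epimers at the nitro carbon. NaOMe/MeOH (0 °C) converts it to the sodium nitronate F15, which buffered aqueous TiCl3/NH4OAc turns into 13 (Nef reaction: reduction of the nitronate by trivalent titanium, then hydrolysis of the imine at pH 5–6).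

## Further compounds

F1 | step 2 | (3S,6E)-3,7,11-trimethyl-3-(prop-2-yn-1-yloxy)dodeca-1,6,10-triene | C=C[C@@](C)(OCC#C)CC/C=C(\C)CCC=C(C)C
F2 | step 2 | dilithiated propargyl ether (not isolated) | C=C[C@@](C)(OC([Li])C#C[Li])CC/C=C(\C)CCC=C(C)C
F3 | step 2 | dilithium alkoxide acetylide of F4 (not isolated) | [Li]C#C[C@H](O[Li])C/C=C(\C)CC/C=C(\C)CCC=C(C)C
F4 | step 2 | (3R,5E,9E)-6,10,14-trimethylpentadeca-5,9,13-trien-1-yn-3-ol | C#C[C@H](O)C/C=C(\C)CC/C=C(\C)CCC=C(C)C
F5 | step 2 | 7-oxa-2-azabicyclo[2.2.1]hepta-2,5-diene cycloadduct of F4 and 4-phenyloxazole (not isolated) | C12N=C(c3ccccc3)C(O1)C=C2[C@H](O)C/C=C(\C)CC/C=C(\C)CCC=C(C)C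
F6 | step 4 | (2E,6E,10S)-2,6,10-trimethyldodeca-2,6,11-triene-1,10-diol | C=C[C@@](C)(O)CC/C=C(\C)CC/C=C(\C)CO
F7 | step 4 | (3S,6E,10E)-12-{[tert-butyl(dimethyl)silyl]oxy}-3,7,11-trimethyldodeca-1,6,10-trien-3-ol | C=C[C@@](C)(O)CC/C=C(\C)CC/C=C(\C)CO[Si](C)(C)C(C)(C)C
F8 | step 4 | potassium silyloxy alkoxide of F7 (not isolated) | C=C[C@@](C)([O-])CC/C=C(\C)CC/C=C(\C)CO[Si](C)(C)C(C)(C)C.[K+]
F9 | step 4 | silyloxy furylmethyl ether, tert-butyl{[(2E,6E,10S)-10-(furan-3-ylmethoxy)-2,6,10-trimethyldodeca-2,6,11-trien-1-yl]oxy}dimethylsilane | C=C[C@@](C)(OCc1ccoc1)CC/C=C(\C)CC/C=C(\C)CO[Si](C)(C)C(C)(C)C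
F10 | step 4 | lithiated silyloxy ether (not isolated) | C=C[C@@](C)(OC([Li])c1ccoc1)CC/C=C(\C)CC/C=C(\C)CO[Si](C)(C)C(C)(C)C
F11 | step 4 | lithium silyloxy alkoxide of F12 (not isolated) | c1cocc1[C@H]([O-])C/C=C(\C)CC/C=C(\C)CC/C=C(\C)CO[Si](C)(C)C(C)(C)C.[Li+]
F12 | step 4 | (1R,3E,7E,11E)-13-{[tert-butyl(dimethyl)silyl]oxy}-1-(furan-3-yl)-4,8,12-trimethyltrideca-3,7,11-trien-1-ol | c1cocc1[C@H](O)C/C=C(\C)CC/C=C(\C)CC/C=C(\C)CO[Si](C)(C)C(C)(C)C
F13 | step 4 | (1S,3E,7E,11E)-13-{[tert-butyl(dimethyl)silyl]oxy}-1-(furan-3-yl)-4,8,12-trimethyltrideca-3,7,11-trien-1-yl 4-nitrobenzoate | c1cocc1[C@@H](OC(=O)c1ccc(cc1)[N+](=O)[O-])C/C=C(\C)CC/C=C(\C)CC/C=C(\C)CO[Si](C)(C)C(C)(C)C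
F14 | step 6 | (1S,3E,7E,11E)-1-(furan-3-yl)-4,8,12,16-tetramethyl-14-nitroheptadeca-3,7,11-trien-1-ol | c1cocc1[C@@H](O)C/C=C(\C)CC/C=C(\C)CC/C=C(\C)CC(CC(C)C)[N+](=O)[O-]
F15 | step 6 | sodium nitronate of F14 (not isolated) | c1cocc1[C@@H](O)C/C=C(\C)CC/C=C(\C)CC/C=C(\C)CC(CC(C)C)=[N+]([O-])[O-].[Na+]
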